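The arene is not functionalised but made last. Ring carbons C1–C6 of the resorcylate are read as C2–C7 of a 3,5,7-triketo ester, so the pyran CH2 (on the carbon between two ketones) and the pyran oxygen are fixed by chain position, not by arene regiocontrol. The key step heats open-chain diketo-dioxinone 20: its acylketene is caught by the remote (R)-carbinol to give a 16-membered tetraoxo lactone, transannular aldol aromatisation contracts this to the 12-membered benzolactone, and the phenol so created closes the pyran on the side-chain oxolane ketal. The precursor is a linear chain carrying a preformed 2-methoxyoxolane made from (S)-β-methyl-γ-butyrolactone.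

Key step: step 11

Remark: the oxolane ketal carbon of 4–23 is carried as an epimer mixture because it becomes planar (oxocarbenium ion) in step 11, and (S)-4-methyldihydrofuran-2(3H)-one is taken as a catalogue lactone.

Step 1
Reactants: 1 (S)-4-methyldihydrofuran-2(3H)-one
Product: 3 (3S,4S)-4-methyl-3-(prop-2-en-1-yl)dihydrofuran-2(3H)-one, via lithium enolate 2 (not isolated)
Conditions: LDA, THF, −78 °C; allyl bromide, −78 → −30 °C
Reagents that add atoms: allyl bromide, C=CCBr
Why: Enolate alkylation in which the lithium enolate of the γ-lactone should take the allyl group on the face opposite the adjacent C-4 methyl, so that the new C-3 centre is set trans (3S) by substrate control.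

Step 2
Reactants: 3 (3S,4S)-4-methyl-3-(prop-2-en-1-yl)dihydrofuran-2(3H)-one
Product: 5 (3S,4S)-2-methoxy-2,4-dimethyl-3-(prop-2-en-1-yl)oxolane (C-2 epimers), via lactol 4 (not isolated)
Conditions: MeLi (1.05 equiv), THF, −78 °C; H2O; then MeOH, PPTS (cat.), 4 Å MS, rt
Reagents that add atoms: methyllithium, [Li]C; methanol, CO
Why: Single addition of methyllithium to a lactone at low temperature should stop at the lithium lactolate, and acid-catalysed ketalisation of the resulting γ-hydroxy ketone with methanol masks the ketone as a base-stable cyclic mixed ketal whose ketal carbon is left as an epimer mixture.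

Step 3
Reactants: 5 (3S,4S)-2-methoxy-2,4-dimethyl-3-(prop-2-en-1-yl)oxolane
Product: 7 3-[(3S,4S)-2-methoxy-2,4-dimethyloxolan-3-yl]propan-1-ol, via B-alkyl-9-BBN 6 (not isolated)
Conditions: 9-BBN, THF, 0 °C → rt; then NaOH, H2O2, 0 °C
Reagents that add atoms: hydrogen peroxide, OO
Why: Brown hydroboration–oxidation, in which 9-BBN adds to the terminal alkene with anti-Markovnikov regiochemistry and the basic peroxide work-up leaves the ketal untouched.

Step 4
Reactants: 7 3-[(3S,4S)-2-methoxy-2,4-dimethyloxolan-3-yl]propan-1-ol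
Product: 8 3-[(3S,4S)-2-methoxy-2,4-dimethyloxolan-3-yl]propanal
Conditions: TPAP (5 mol%), NMO, 4 Å MS, CH2Cl2, rt
Reagents that add atoms: none
Why: Ley–Griffith oxidation is neutral, stops at the aldehyde and should not disturb the acid-labile ketal.

Step 5
Reactants: 8 3-[(3S,4S)-2-methoxy-2,4-dimethyloxolan-3-yl]propanal; 9 2,2,6-trimethyl-4H-1,3-dioxin-4-one
Product: 11 6-{2-hydroxy-4-[(3S,4S)-2-methoxy-2,4-dimethyloxolan-3-yl]butyl}-2,2-dimethyl-4H-1,3-dioxin-4-one (carbinol epimers), via lithium dienolate 10 (not isolated)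
Conditions: 9, LDA, THF, −78 °C; then 8; H2O
Reagents that add atoms: none
Why: Vinylogous aldol addition in which the lithium dienolate of the dioxinone should react at its exocyclic γ-carbon with the aliphatic aldehyde, the new carbinol centre being formed as a mixture that is erased in step 6.

Step 6
Reactants: 11 6-{2-hydroxy-4-[(3S,4S)-2-methoxy-2,4-dimethyloxolan-3-yl]butyl}-2,2-dimethyl-4H-1,3-dioxin-4-one
Product: 12 6-{4-[(3S,4S)-2-methoxy-2,4-dimethyloxolan-3-yl]-2-oxobutyl}-2,2-dimethyl-4H-1,3-dioxin-4-one
Conditions: DMP, pyridine, CH2Cl2, 0 °C → rt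
Reagents that add atoms: none
Why: Dess–Martin oxidation of the β-hydroxy dioxinone under pyridine buffering should give the β-keto dioxinone without touching ketal or dioxinone.

Step 7
Reactants: 13 dec-9-enoic acid
Product: 15 N-methoxy-N-methyldec-9-enamide, via acyl imidazole 14 (not isolated)
Conditions: CDI, CH2Cl2, rt; then MeNH(OMe)·HCl
Reagents that add atoms: N,O-dimethylhydroxylamine hydrochloride, CNOC.Cl
Why: Weinreb amide formation through the acyl imidazole is a standard acyl substitution that tolerates the terminal alkene.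

Step 8
Reactants: 15 N-methoxy-N-methyldec-9-enamide
Product: 16 N-methoxy-N-methyl-9-oxodecanamide
Conditions: PdCl2 (10 mol%), CuCl (co-catalyst), O2 (1 atm), DMF/H2O (7:1), rt
Reagents that add atoms: water, O (ketone oxygen; O2 is the terminal oxidant)
Why: Tsuji–Wacker oxidation should convert the terminal alkene into the methyl ketone with Markovnikov regiochemistry while the amide stays inert.

Step 9
Reactants: 16 N-methoxy-N-methyl-9-oxodecanamide
Product: 17 (9R)-9-hydroxy-N-methoxy-N-methyldecanamide
Conditions: ketoreductase (anti-Prelog, (R)-selective alcohol dehydrogenase), NADP+ (cat.), i-PrOH, phosphate buffer pH 7, 30 °C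
Reagents that add atoms: none
Why: Enzymatic carbonyl reduction by a ketoreductase, in which hydride from NADPH (recycled by propan-2-ol) is delivered to one face of the methyl ketone held with its methyl group in the small pocket, so that the (R)-carbinol is set by the catalyst.

Step 10
Reactants: 12 6-{4-[(3S,4S)-2-methoxy-2,4-dimethyloxolan-3-yl]-2-oxobutyl}-2,2-dimethyl-4H-1,3-dioxin-4-one; 17 (9R)-9-hydroxy-N-methoxy-N-methyldecanamide
Product: 20 6-[(12R)-12-hydroxy-3-{[(3S,4S)-2-methoxy-2,4-dimethyloxolan-3-yl]methyl}-2,4-dioxotridecyl]-2,2-dimethyl-4H-1,3-dioxin-4-one, via dianion 18 (not isolated), via lithium alkoxide 19 (not isolated)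
Conditions: 12, LDA (3.2 equiv), THF, −78 °C; then 17 premixed with LDA (1.0 equiv), −78 → −20 °C; H2O
Reagents that add atoms: none
Why: Claisen-type γ-acylation of a β-dicarbonyl dianion, in which the more reactive terminal carbanion should attack the Weinreb amide (chelated tetrahedral intermediate, no over-addition) while the alkoxide of 17 is a spectator, the new centre between the two ketones being enolisable and lost in step 11.

Step 11
Reactants: 20 6-[(12R)-12-hydroxy-3-{[(3S,4S)-2-methoxy-2,4-dimethyloxolan-3-yl]methyl}-2,4-dioxotridecyl]-2,2-dimethyl-4H-1,3-dioxin-4-one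
Product: 24 O-demethyl-lasiodiplactone A (free phenol ortho to the lactone carbonyl), via acylketene 21 (not isolated), via macrocyclic triketo lactone 22 (not isolated), via resorcylate 23 (not isolated)
Conditions: PhMe (1 mM), 110 °C; then Cs2CO3 (0.2 equiv), i-PrOH/CH2Cl2, rt; then CSA (0.5 equiv), CH2Cl2, 4 Å MS, rt
Reagents that add atoms: none
Why: Heating should cause retro-hetero-Diels–Alder loss of acetone from the dioxinone to give acylketene 21, which the C-12 hydroxyl captures through oxygen with retention to close the 16-membered lactone 22, an acylketene macrolactonisation favoured over oligomerisation by high dilution. Carbonate should then enolise C-3 of 22 (between ester and ketone), which adds across the ring to the C-8 ketone in a 6-(enolendo)-exo-trig aldol, and dehydration with enolisation gives the benzene ring of 23 and with it the 12-membered lactone, the known biomimetic polyketide aromatisation run transannularly as a 16-to-12 ring contraction. Acid should then ionise the 2-methoxyoxolane to a cyclic oxocarbenium ion that only the new phenol ortho to the side chain can reach, closing the pyran 6-exo-trig. The one new stereocentre, the ketal carbon, is set by the adjacent ring-fusion CH from step 1, because the arylmethyl tether can deliver oxygen only to its own face (cis-fused bicycle), and reversibility under acid should let the isomer with the exo methyl accumulate. The step needs aldol closure (C-3 to C-8) rather than Claisen or pyranone closure, which carbonate conditions and the substituted, hindered C-7 favour, and it needs no arene regiocontrol, since C-7 of the macrocycle already carries the side chain between the ketones that become C–O and C–alkyl of the arene.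

Step 12
Reactants: 24 O-demethyl-lasiodiplactone A
Product: 25 lasiodiplactone A
Conditions: MeI, K2CO3, acetone, 50 °C
Reagents that add atoms: iodomethane, CI
Why: Williamson-type O-methylation of the single remaining phenol, hydrogen-bonded to the lactone carbonyl, should proceed under mild base to which ketal and lactone are stable and which touches no stereocentre.

Compound list
1 | (S)-4-methyldihydrofuran-2(3H)-one [(S)-β-methyl-γ-butyrolactone] | O=C1C[C@H](C)CO1 | starting material
2 | lithium enolate of 1 | [Li]OC1=C[C@H](C)CO1 | intermediate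
3 | (3S,4S)-4-methyl-3-(prop-2-en-1-yl)dihydrofuran-2(3H)-one (trans) | C=CC[C@H]1[C@H](C)COC1=O | intermediate
4 | (3S,4S)-2,4-dimethyl-3-(prop-2-en-1-yl)oxolan-2-ol (lactol, C-2 epimers) | C=CC[C@H]1[C@H](C)COC1(C)O | intermediate
5 | (3S,4S)-2-methoxy-2,4-dimethyl-3-(prop-2-en-1-yl)oxolane (C-2 epimers) | C=CC[C@H]1[C@H](C)COC1(C)OC | intermediate
6 | 9-{3-[(3S,4S)-2-methoxy-2,4-dimethyloxolan-3-yl]propyl}-9-borabicyclo[3.3.1]nonane | C1CC2CCCC(C1)B2CCC[C@H]1[C@H](C)COC1(C)OC | intermediate
7 | 3-[(3S,4S)-2-methoxy-2,4-dimethyloxolan-3-yl]propan-1-ol | OCCC[C@H]1[C@H](C)COC1(C)OC | intermediate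
8 | 3-[(3S,4S)-2-methoxy-2,4-dimethyloxolan-3-yl]propanal | O=CCC[C@H]1[C@H](C)COC1(C)OC | intermediate
9 | 2,2,6-trimethyl-4H-1,3-dioxin-4-one | CC1=CC(=O)OC(C)(C)O1 | starting material
10 | lithium dienolate of 9 | C=C1C=C(O[Li])OC(C)(C)O1 | intermediate
11 | 6-{2-hydroxy-4-[(3S,4S)-2-methoxy-2,4-dimethyloxolan-3-yl]butyl}-2,2-dimethyl-4H-1,3-dioxin-4-one | CC1(C)OC(=O)C=C(CC(O)CC[C@H]2[C@H](C)COC2(C)OC)O1 | intermediate
12 | 6-{4-[(3S,4S)-2-methoxy-2,4-dimethyloxolan-3-yl]-2-oxobutyl}-2,2-dimethyl-4H-1,3-dioxin-4-one | CC1(C)OC(=O)C=C(CC(=O)CC[C@H]2[C@H](C)COC2(C)OC)O1 | intermediate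
13 | dec-9-enoic acid | C=CCCCCCCCC(=O)O | starting material
14 | 1-(dec-9-enoyl)imidazole | C=CCCCCCCCC(=O)n1ccnc1 | intermediate
15 | N-methoxy-N-methyldec-9-enamide | C=CCCCCCCCC(=O)N(C)OC | intermediate
16 | N-methoxy-N-methyl-9-oxodecanamide | CC(=O)CCCCCCCC(=O)N(C)OC | intermediate
17 | (9R)-9-hydroxy-N-methoxy-N-methyldecanamide | C[C@@H](O)CCCCCCCC(=O)N(C)OC | intermediate
18 | dilithium dianion (dienediolate) of 12 | [Li]OC1=CC(=CC(O[Li])=CC[C@H]2[C@H](C)COC2(C)OC)OC(C)(C)O1 | intermediate
19 | lithium alkoxide of 17 | C[C@@H](O[Li])CCCCCCCC(=O)N(C)OC | intermediate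
20 | 6-[(12R)-12-hydroxy-3-{[(3S,4S)-2-methoxy-2,4-dimethyloxolan-3-yl]methyl}-2,4-dioxotridecyl]-2,2-dimethyl-4H-1,3-dioxin-4-one | CC1(C)OC(=O)C=C(CC(=O)C(C[C@H]2[C@H](C)COC2(C)OC)C(=O)CCCCCCC[C@@H](C)O)O1 | intermediate
21 | acylketene from 20: (14R)-14-hydroxy-5-{[(3S,4S)-2-methoxy-2,4-dimethyloxolan-3-yl]methyl}-3,5... open-chain 3,5,7-trioxo ketene (O=C=CH–CO–CH2–CO–CH(R)–CO–(CH2)7–CH(OH)CH3) | O=C=CC(=O)CC(=O)C(C[C@H]1[C@H](C)COC1(C)OC)C(=O)CCCCCCC[C@@H](C)O | intermediate
22 | (16R)-7-{[(3S,4S)-2-methoxy-2,4-dimethyloxolan-3-yl]methyl}-16-methyl-1-oxacyclohexadecane-2,4,6,8-tetrone | C[C@@H]1CCCCCCCC(=O)C(C[C@H]2[C@H](C)COC2(C)OC)C(=O)CC(=O)CC(=O)O1 | intermediate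
23 | (3R)-12,14-dihydroxy-11-{[(3S,4S)-2-methoxy-2,4-dimethyloxolan-3-yl]methyl}-3-methyl-3,4,5,6,7,8,9,10-octahydro-1H-2-benzoxacyclododecin-1-one | C[C@@H]1CCCCCCCc2c(C[C@H]3[C@H](C)COC3(C)OC)c(O)cc(O)c2C(=O)O1 | intermediate
24 | O-demethyl-lasiodiplactone A (target with OH in place of OMe) | Oc1cc2c(c3c1C(=O)O[C@H](C)CCCCCCC3)C[C@H]1[C@H](C)CO[C@@]1(C)O2 | intermediate
25 | lasiodiplactone A | COc1cc2c(c3c1C(=O)O[C@H](C)CCCCCCC3)C[C@H]1[C@H](C)CO[C@@]1(C)O2 | target

Total step count: 12. Longest linear sequence: 9 steps (steps 1–6, 10, 11 and 12, from lactone 1).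

Steps most likely to fail

Step 11. The acylketene may be intercepted by the enol oxygen of the diketone (pyranone formation) or by a second molecule before the remote hydroxyl reaches it, and the transannular aldol may be slow in the substituted macrocycle. The fallback, from 20 back to 24, separates ring construction from macrocyclisation. Compound 20 is heated in toluene with excess allyl alcohol so that the ketene is captured intermolecularly, and the same carbonate and CSA treatment aromatises the open-chain triketo ester and closes the ketal to give the allyl ester of the seco acid F1. Pd(PPh3)4 with morpholine removes the allyl group to give the seco acid F2. A Corey–Nicolaou thiol-ester macrolactonisation (2,2'-dipyridyl disulfide, PPh3; then AgOTf at high dilution), which acylates the carbinol oxygen with retention, returns to 24.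

Step 10. Proton transfer from the amide to the dianion, or sluggish C-acylation at the secondary carbanion, may leave 12 and 17 unchanged. The fallback, from 12 and 17 back to 20, makes the C–C bond by aldol addition instead of acyl substitution. Alcohol 17 is silylated (TESCl, imidazole) to the triethylsilyl ether F3 and reduced with DIBAL-H at −78 °C to the aldehyde F4. Dianion 18 adds to it to give the β-hydroxy ketone F5, Dess–Martin oxidation gives the silylated diketo-dioxinone F6, and pyridine-buffered HF·pyridine removes the silyl group to return to 20.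

Step 2. A second addition of methyllithium to the ring-opened ketone, or loss of the mixed ketal by hydrolysis or elimination on isolation, may erode the material. The fallback, from 3 back to 4, opens the lactone with Me(MeO)NH·HCl and AlMe3 to the hydroxy Weinreb amide F7. Its magnesium chelate should take up exactly one methyl group from excess MeMgBr (THF, 0 °C) and give lactol 4 on work-up, which is ketalised to 5 as in step 2.

Further compounds
F1 | step 11 | allyl ester of the seco acid of 24 (furochromene ketal closed, free (R)-carbinol and 2-OH) | C=CCOC(=O)c1c(O)cc2c(c1CCCCCCC[C@@H](C)O)C[C@H]1[C@H](C)CO[C@@]1(C)O2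
F2 | step 11 | seco acid of 24 | OC(=O)c1c(O)cc2c(c1CCCCCCC[C@@H](C)O)C[C@H]1[C@H](C)CO[C@@]1(C)O2
F3 | step 10 | (9R)-N-methoxy-N-methyl-9-(triethylsilyloxy)decanamide | C[C@@H](O[Si](CC)(CC)CC)CCCCCCCC(=O)N(C)OC
F4 | step 10 | (9R)-9-(triethylsilyloxy)decanal | C[C@@H](O[Si](CC)(CC)CC)CCCCCCCC=O
F5 | step 10 | 6-[(12R)-4-hydroxy-3-{[(3S,4S)-2-methoxy-2,4-dimethyloxolan-3-yl]methyl}-2-oxo-12-(triethylsilyloxy)tridecyl]-2,2-dimethyl-4H-1,3-dioxin-4-one | CC1(C)OC(=O)C=C(CC(=O)C(C[C@H]2[C@H](C)COC2(C)OC)C(O)CCCCCCC[C@@H](C)O[Si](CC)(CC)CC)O1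
F6 | step 10 | triethylsilyl ether of 20 | CC1(C)OC(=O)C=C(CC(=O)C(C[C@H]2[C@H](C)COC2(C)OC)C(=O)CCCCCCC[C@@H](C)O[Si](CC)(CC)CC)O1
F7 | step 2 | (2S,3S)-4-hydroxy-N-methoxy-N,3-dimethyl-2-(prop-2-en-1-yl)butanamide | C=CC[C@H](C(=O)N(C)OC)[C@H](C)CO
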